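A direct plan would make ring C last from two finished arenes: the lithium enolate of 3-benzyloxy-2,4,5-trimethoxyacetophenone A1 would be C-acylated with 2,6-difluoro-4-methoxybenzoyl chloride A2, and the diketone would be closed by intramolecular SNAr to 3'-benzyloxy-5-fluoro-7,2',4',5'-tetramethoxyflavone A3. Fluoride would then be displaced by benzyl alkoxide to give 5,3'-bis(benzyloxy)-7,2',4',5'-tetramethoxyflavone A4, and both benzyl ethers of A4 would be hydrogenolysed.
Its weakest steps would be:
- The Friedel–Crafts acetylation that puts the acetyl group of A1 on ring B: the site would rest only on an acetoxy group being a poorer donor than methoxy, and an acetylation before and a deacetylation/benzylation after would be spent on one acetyl group.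
- The displacement of the C5 fluoride of A3 by benzyl alkoxide to reach A4: it would run on the most advanced material, activated by one carbonyl only, against alkoxide addition at C2 and opening of ring C, and would need a hydrogenolysis after it.
- The one-flask acylation of the enolate of A1 with A2 and SNAr closure of ring C: O-acylation or double acylation by the hindered acid chloride A2 would consume both advanced fragments.

Plan of the new route:
- The retrosynthesis cuts C2–C1' (ring C to ring B) first, then C3'–O (back to C3'–CHO) and the formyl C–C bond of ring B; ring C goes back to O1–C2 and C2–C3 on an acetophenone.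
- Ring A is bought with both oxygens in place, ring C is closed on it first, and ring B is joined last by a twofold C–H coupling.
- Feature used: C2 of ring C is the hydrogen-bearing β-carbon of the chromone enone. C1' of ring B is para to the 4'-methoxy and ortho to the 2'-methoxy group, while the only other free position, C6', is para to C3'.
- With the 3'-oxygen carried as a formyl group (a masked hydroxyl, put in by lithiation between the two methoxy groups), C6' is deactivated and palladation is steered to C1'.
- No Friedel–Crafts step, no ester shuffling and no fluoride exchange arise: the 5-OH is present from the start, and ring C is made from a cheap acetophenone rather than from two advanced fragments.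

Key step: step 4

Assumption: 2',6'-dihydroxy-4'-methoxyacetophenone (1) and 1,2,4-trimethoxybenzene (5) are bought; the target has no stereocentre.

Step 1
Reactants: 1 2',6'-dihydroxy-4'-methoxyacetophenone
Product: 3 5-hydroxy-7-methoxychromone, via dimethylaminopropenone 2 (not isolated)
Conditions: Me2NCH(OMe)2 (2.5 equiv), toluene, 80 °C; concentrate; conc. HCl, CH2Cl2, 40 °C
Reagents that add atoms: N,N-dimethylformamide dimethyl acetal COC(OC)N(C)C (C2 of ring C; NMe2 of 2)
Why: Aminomethylenation of the methyl ketone should give enaminone 2, and on acidification one of the two equivalent ortho phenols adds to the β-carbon and dimethylamine is lost (enaminone route to chromones), which closes ring C and leaves the other phenol as the chelated 5-OH.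

Step 2
Reactants: 3 5-hydroxy-7-methoxychromone
Product: 4 5-acetoxy-7-methoxychromone
Conditions: Ac2O, pyridine, cat. DMAP, CH2Cl2, rt → 40 °C
Reagents that add atoms: acetic anhydride CC(=O)OC(C)=O
Why: DMAP-catalysed O-acylation should also acylate the chelated peri phenol, which removes the hydroxy-ketone chelate that would bind divalent palladium in step 4 and lowers the nucleophilicity of C6 and C8 of ring A.

Step 3
Reactants: 5 1,2,4-trimethoxybenzene
Product: 7 2,3,6-trimethoxybenzaldehyde, via 2,3,6-trimethoxyphenyllithium 6 (not isolated)
Conditions: n-BuLi, THF, 0 °C → rt; DMF, −78 °C → rt; 1 M HCl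
Reagents that add atoms: n-butyllithium [Li]CCCC (Li of 6 only); N,N-dimethylformamide CN(C)C=O (formyl group)
Why: Directed ortho-metalation removes the only proton held between two methoxy groups, and formylation of the aryllithium with DMF puts a formyl group, the masked 3'-hydroxyl, on that carbon.

Step 4
Reactants: 4 5-acetoxy-7-methoxychromone; 7 2,3,6-trimethoxybenzaldehyde (5 equiv, excess recovered)
Product: 8 5-acetoxy-3'-formyl-7,2',4',5'-tetramethoxyflavone
Conditions: Pd(OAc)2 (15 mol %), AgOAc (3 equiv), PivOH, 110 °C, Ar
Reagents that add atoms: none
Why: Pivalate-assisted electrophilic C–H palladation of 7 at C5 should give an aryl complex of divalent palladium that adds syn across C2=C3 of 4 in the conjugate sense (aryl to C2, palladium to C3); the palladium enolate equilibrates through its oxygen-bound form, syn β-hydride elimination restores C2=C3, and zerovalent palladium is returned to the divalent state by two equivalents of monovalent silver. The closest known reaction type is the palladium-catalysed dehydrogenative (Fujiwara–Moritani-type) C2-arylation of chromones with arene C–H partners. No ring is closed and no stereocentre is formed; the step joins ring B to the finished A/C bicycle through C2–C1'. On 7, C5–H is ortho to the 6-methoxy and para to the 2-methoxy group and only meta to the formyl group, whereas the only other C–H, at C4, is para to the formyl group and deactivated. On 4, the aryl group goes to C2 because carbopalladation places palladium α to the carbonyl, and C6–H and C8–H of ring A are each flanked by two substituents on a ring deactivated by the acetate and the C4 carbonyl. Arene 7 is used in excess so that its palladation outruns direct palladation of 4 at C3.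

Step 5
Reactants: 8 5-acetoxy-3'-formyl-7,2',4',5'-tetramethoxyflavone
Product: 10 5,3'-dihydroxy-7,2',4',5'-tetramethoxyflavone, via aryl formate 9 (not isolated)
Conditions: mCPBA, CH2Cl2, 0 °C → rt; aq. Na2S2O3/NaHCO3 wash; cat. K2CO3, MeOH, rt, Ar; 1 M HCl
Reagents that add atoms: 3-chloroperoxybenzoic acid OOC(=O)c1cccc(Cl)c1 (oxygen at C3')
Why: In the Baeyer–Villiger (Dakin-type) oxidation the electron-rich aryl group with two ortho methoxy groups should migrate in the Criegee adduct to give formate 9, while the flavone enone and the aryl ethers are inert to the peracid; carbonate-catalysed methanolysis (Zemplén-type transesterification) then removes the formate and the 5-acetate together.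

Compound list
1 | 2',6'-dihydroxy-4'-methoxyacetophenone | CC(=O)c1c(O)cc(OC)cc1O | starting material
2 | (E)-1-(2,6-dihydroxy-4-methoxyphenyl)-3-(dimethylamino)prop-2-en-1-one | CN(C)/C=C/C(=O)c1c(O)cc(OC)cc1O | intermediate
3 | 5-hydroxy-7-methoxychromone (5-hydroxy-7-methoxy-4H-chromen-4-one) | COc1cc(O)c2c(=O)ccoc2c1 | intermediate
4 | 5-acetoxy-7-methoxychromone (7-methoxy-4-oxo-4H-chromen-5-yl acetate) | COc1cc(OC(C)=O)c2c(=O)ccoc2c1 | intermediate
5 | 1,2,4-trimethoxybenzene | COc1ccc(OC)c(OC)c1 | starting material
6 | 2,3,6-trimethoxyphenyllithium | [Li]c1c(OC)ccc(OC)c1OC | intermediate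
7 | 2,3,6-trimethoxybenzaldehyde | O=Cc1c(OC)ccc(OC)c1OC | intermediate
8 | 5-acetoxy-3'-formyl-7,2',4',5'-tetramethoxyflavone | COc1cc(OC(C)=O)c2c(=O)cc(-c3cc(OC)c(OC)c(C=O)c3OC)oc2c1 | intermediate
9 | 5-acetoxy-3'-formyloxy-7,2',4',5'-tetramethoxyflavone | COc1cc(OC(C)=O)c2c(=O)cc(-c3cc(OC)c(OC)c(OC=O)c3OC)oc2c1 | intermediate
10 | 5,3'-dihydroxy-7,2',4',5'-tetramethoxyflavone | COc1cc(O)c2c(=O)cc(-c3cc(OC)c(OC)c(O)c3OC)oc2c1 | target

Total step count: 5. Longest linear sequence: 4 (steps 1, 2, 4, 5).

Steps most likely to fail

Step 4 (key step). The C–H palladation of the formyl-deactivated arene may be too slow, so that palladation of the chromone at C3, homocoupling or decarbonylation of the aldehyde takes over, or the two arene C–H bonds may not be told apart cleanly. The fallback sets out from 7, keeps the C2–C1' disconnection and fixes the site beforehand by known chemistry. NBS in MeCN at rt should brominate the same position (para to methoxy, meta to formyl) to give 3-bromo-2,5,6-trimethoxybenzaldehyde F1. Miyaura borylation of F1 (B2pin2, Pd(dppf)Cl2, KOAc, dioxane, 90 °C) should give 2,5,6-trimethoxy-3-(4,4,5,5-tetramethyl-1,3,2-dioxaborolan-2-yl)benzaldehyde F2. NaIO4/NH4OAc in aqueous acetone should cleave the pinacol ester of F2 to (3-formyl-2,4,5-trimethoxyphenyl)boronic acid F3. Conjugate addition of F3 to chromone 4, catalysed by Pd(OCOCF3)2/2,2'-bipyridine in aqueous AcOH–THF at 60 °C, should give racemic 5-acetoxy-3'-formyl-7,2',4',5'-tetramethoxyflavanone F4. Dehydrogenation of F4 with DDQ in dioxane at 100 °C should bring the route back at 8.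

Step 5. The peracid may attack ring C of the flavone, or the electron-poor chromonyl substituent meta to the formyl-bearing carbon may slow aryl migration in the Criegee adduct so that hydride migrates and the benzoic acid forms. The fallback sets out from 7, where the migrating ring carries no such substituent and no flavone is present, and moves the oxygen insertion ahead of the union. mCPBA in CH2Cl2 should give 2,3,6-trimethoxyphenyl formate F5. Methanolysis of F5 (K2CO3, MeOH) should give 2,3,6-trimethoxyphenol F6. Ac2O/pyridine should turn F6 into 2,3,6-trimethoxyphenyl acetate F7. Oxidative coupling of F7 with 4 under the conditions of step 4 should give 5,3'-diacetoxy-7,2',4',5'-tetramethoxyflavone F8; the site would then rest only on para-methoxy against para-acetoxy, so a regioisomer may have to be separated. K2CO3 in MeOH should remove both acetates of F8 and come back to the route at 10.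

Step 1. The acetal may O-methylate a free phenol on heating, or the enaminone may not close cleanly. The fallback sets out from 1 and brings in C2 by a Claisen C-formylation instead. NaH (4 equiv) and ethyl formate in THF, 0 °C → rt, should give after acidification the cyclic hemiacetal 2,5-dihydroxy-7-methoxychroman-4-one F9. Conc. HCl in AcOH at 60 °C should dehydrate F9 and come back to the route at 3.

Further compounds
F1 | step 4 | 3-bromo-2,5,6-trimethoxybenzaldehyde | O=Cc1c(OC)c(Br)cc(OC)c1OC
F2 | step 4 | 2,5,6-trimethoxy-3-(4,4,5,5-tetramethyl-1,3,2-dioxaborolan-2-yl)benzaldehyde | O=Cc1c(OC)c(B2OC(C)(C)C(C)(C)O2)cc(OC)c1OC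
F3 | step 4 | (3-formyl-2,4,5-trimethoxyphenyl)boronic acid | O=Cc1c(OC)c(B(O)O)cc(OC)c1OC
F4 | step 4 | (±)-5-acetoxy-3'-formyl-7,2',4',5'-tetramethoxyflavanone | COc1cc(OC(C)=O)c2C(=O)CC(c3cc(OC)c(OC)c(C=O)c3OC)Oc2c1
F5 | step 5 | 2,3,6-trimethoxyphenyl formate | COc1ccc(OC)c(OC)c1OC=O
F6 | step 5 | 2,3,6-trimethoxyphenol | COc1ccc(OC)c(OC)c1O
F7 | step 5 | 2,3,6-trimethoxyphenyl acetate | COc1ccc(OC)c(OC)c1OC(C)=O
F8 | step 5 | 5,3'-diacetoxy-7,2',4',5'-tetramethoxyflavone | COc1cc(OC(C)=O)c2c(=O)cc(-c3cc(OC)c(OC)c(OC(C)=O)c3OC)oc2c1
F9 | step 1 | (±)-2,5-dihydroxy-7-methoxychroman-4-one | COc1cc(O)c2C(=O)CC(O)Oc2c1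
A1 | direct plan | 3-benzyloxy-2,4,5-trimethoxyacetophenone | CC(=O)c1cc(OC)c(OC)c(OCc2ccccc2)c1OC
A2 | direct plan | 2,6-difluoro-4-methoxybenzoyl chloride | COc1cc(F)c(C(=O)Cl)c(F)c1
A3 | direct plan | 3'-benzyloxy-5-fluoro-7,2',4',5'-tetramethoxyflavone | COc1cc(F)c2c(=O)cc(-c3cc(OC)c(OC)c(OCc4ccccc4)c3OC)oc2c1
A4 | direct plan | 5,3'-bis(benzyloxy)-7,2',4',5'-tetramethoxyflavone | COc1cc(OCc2ccccc2)c3c(=O)cc(-c4cc(OC)c(OC)c(OCc5ccccc5)c4OC)oc3c1
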